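**Retrosynthetic overview**
1. Wailupemycin I ⇐ global O-debenzylation of 41 ⇐ methylene bridging of two 4-hydroxy-2-pyrones of similar size: tetralone–pyrone 26 plus naphthyl–pyrone Mannich base 39 (bridge carbon from Eschenmoser's salt).
2. In each half the pyrone is the last ring made: methyl ketone → silyl enol ether + malonyl dichloride (21 → 24 and 35 → 37).
3. Tetralone half: the carbocycle is closed by ring-closing metathesis, then C3/C4 are set by OH-directed epoxidation and anti cuprate opening. The C1 carbinol comes from an asymmetric allylboration, controls both centres, and is oxidised to the ketone at the end.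
4. Naphthalene half: the second benzene ring is formed by Michael addition/C-arylation/deacetylation of ynone 30 with pentane-2,4-dione.
5. Both arenes come from 3-bromophenol through aldehyde 5.

Assumptions: the sense of induction in step 6 follows the precedent for aryl aldehydes ((S)-acid gives the S carbinol); Grignard reagents 9 and 17 are bought as solutions.

**Step 1**
Reactants: 1 3-bromophenol
Product: 2 1-(benzyloxy)-3-bromobenzene
Conditions: BnBr, K2CO3, DMF, 25 °C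
Reagents that add atoms: benzyl bromide, BrCc1ccccc1
Why: Williamson ether synthesis; the benzyl ether masks the phenol to the end and directs the metalation in step 2.

**Step 2**
Reactants: 2 1-(benzyloxy)-3-bromobenzene; 3 N,N-dimethylformamide
Product: 5 2-(benzyloxy)-6-bromobenzaldehyde, via aryllithium 4 (not isolated)
Conditions: LiN(iPr)2, THF, −78 °C; then 3, −78 °C to 0 °C; aq. work-up
Reagents that add atoms: none
Why: Directed ortho-metalation at the C–H flanked by Br and OBn, then formylation at −78 °C before LiBr loss to an aryne can occur.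

**Step 3**
Reactants: 5 2-(benzyloxy)-6-bromobenzaldehyde; 6 potassium ethenyltrifluoroborate
Product: 7 2-(benzyloxy)-6-ethenylbenzaldehyde
Conditions: PdCl2(dppf) (3 mol %), Cs2CO3, THF/H2O 9:1, 80 °C
Reagents that add atoms: none
Why: Suzuki–Miyaura vinylation of the aryl bromide; the aldehyde is inert to the trifluoroborate.

**Step 4**
Reactants: 8 prop-2-yn-1-ol; 9 phenylmagnesium bromide
Product: 11 2-phenylprop-2-en-1-ol, via vinylmagnesium alkoxide 10 (not isolated)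
Conditions: 9 (2.5 equiv), CuI (10 mol %), Et2O, 0 °C to reflux; aq. work-up
Reagents that add atoms: none
Why: Copper-catalysed anti-carbomagnesiation of the propargylic alkoxide puts phenyl on the internal carbon; protonation gives the 2-arylallyl alcohol.

**Step 5**
Reactants: 11 2-phenylprop-2-en-1-ol
Product: 12 4,4,5,5-tetramethyl-2-(2-phenylprop-2-en-1-yl)-1,3,2-dioxaborolane
Conditions: B2pin2, Pd(MeCN)4(BF4)2 (5 mol %), DMSO/MeOH 1:1, 50 °C
Reagents that add atoms: bis(pinacolato)diboron, CC1(C)OB(OC1(C)C)B1OC(C)(C)C(C)(C)O1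
Why: Palladium-catalysed allylic C–OH borylation through a π-allyl intermediate; the symmetrical 2-substituted allyl unit gives one boronate.

**Step 6**
Reactants: 7 2-(benzyloxy)-6-ethenylbenzaldehyde; 12 4,4,5,5-tetramethyl-2-(2-phenylprop-2-en-1-yl)-1,3,2-dioxaborolane
Product: 14 (1S)-1-[2-(benzyloxy)-6-ethenylphenyl]-3-phenylbut-3-en-1-ol, via borate ester 13 (not isolated)
Conditions: (S)-TRIP [(S)-3,3'-bis(2,4,6-triisopropylphenyl)-1,1'-binaphthyl-2,2'-diyl hydrogen phosphate] (5 mol %), toluene, 4 Å MS, −30 °C; then aq. NaHCO3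
Reagents that add atoms: none
Why: Chiral phosphoric acid-catalysed allylboration through a closed chair transition state; the (S)-acid directs attack to the Si face and sets the carbinol carbon as S.

**Step 7**
Reactants: 14 (1S)-1-[2-(benzyloxy)-6-ethenylphenyl]-3-phenylbut-3-en-1-ol
Product: 15 (1S)-8-(benzyloxy)-3-phenyl-1,2-dihydronaphthalen-1-ol
Conditions: second-generation Grubbs catalyst RuCl2(=CHPh)(H2IMes)(PCy3) (5 mol %), CH2Cl2, 40 °C
Reagents that add atoms: none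
Why: Ring-closing metathesis of the styrene with the 1,1-disubstituted alkene closes the six-membered carbocycle; the carbinol centre is untouched.

**Step 8**
Reactants: 15 (1S)-8-(benzyloxy)-3-phenyl-1,2-dihydronaphthalen-1-ol
Product: 16 (1aS,3S,7bS)-4-(benzyloxy)-1a-phenyl-1a,2,3,7b-tetrahydronaphtho[1,2-b]oxiren-3-ol
Conditions: VO(acac)2 (5 mol %), t-BuOOH, CH2Cl2, 0 °C
Reagents that add atoms: tert-butyl hydroperoxide, CC(C)(C)OO
Why: Hydroxyl-directed epoxidation of a cyclic homoallylic alcohol; the vanadate ester delivers oxygen to the alkene face cis to the C1 hydroxyl, which fixes the C3–O configuration.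

**Step 9**
Reactants: 16 (1aS,3S,7bS)-4-(benzyloxy)-1a-phenyl-1a,2,3,7b-tetrahydronaphtho[1,2-b]oxiren-3-ol; 17 bromo(prop-1-en-2-yl)magnesium
Product: 18 (1S,3R,4R)-8-(benzyloxy)-3-phenyl-4-(prop-1-en-2-yl)-1,2,3,4-tetrahydronaphthalene-1,3-diol
Conditions: 17 (4 equiv), CuI (20 mol %), THF, −40 °C to 0 °C; aq. work-up
Reagents that add atoms: none
Why: Copper-catalysed SN2 epoxide opening at the secondary benzylic carbon (the other carbon is fully substituted) with inversion, so the C4 substituent ends trans to the C3 hydroxyl as in the target.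

**Step 10**
Reactants: 18 (1S,3R,4R)-8-(benzyloxy)-3-phenyl-4-(prop-1-en-2-yl)-1,2,3,4-tetrahydronaphthalene-1,3-diol
Product: 19 (1S,3R,4R)-8-(benzyloxy)-3-phenyl-4-(prop-1-en-2-yl)-1,3-bis(triethylsilyloxy)-1,2,3,4-tetrahydronaphthalene
Conditions: Et3SiOTf, 2,6-lutidine, CH2Cl2, −78 °C to 0 °C
Reagents that add atoms: triethylsilyl trifluoromethanesulfonate, CC[Si](CC)(CC)OS(=O)(=O)C(F)(F)F
Why: Silyl triflate protection of both alcohols blocks retro-aldol cleavage of the tertiary carbinol and keeps C1 at the alcohol oxidation level during pyrone construction.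

**Step 11**
Reactants: 19 (1S,3R,4R)-8-(benzyloxy)-3-phenyl-4-(prop-1-en-2-yl)-1,3-bis(triethylsilyloxy)-1,2,3,4-tetrahydronaphthalene
Product: 21 1-[(1R,2R,4S)-5-(benzyloxy)-2-phenyl-2,4-bis(triethylsilyloxy)-1,2,3,4-tetrahydronaphthalen-1-yl]ethan-1-one, via ozonide 20 (not isolated)
Conditions: O3, CH2Cl2, −78 °C (Sudan red end point); then Me2S, −78 °C to 25 °C
Reagents that add atoms: ozone, [O-][O+]=O
Why: Ozonolysis of the 1,1-disubstituted alkene gives the methyl ketone under neutral conditions, so the adjacent stereocentre is not epimerised.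

**Step 12**
Reactants: 21 1-[(1R,2R,4S)-5-(benzyloxy)-2-phenyl-2,4-bis(triethylsilyloxy)-1,2,3,4-tetrahydronaphthalen-1-yl]ethan-1-one; 22 malonyl dichloride
Product: 24 6-[(1S,2R,4S)-5-(benzyloxy)-2-phenyl-2,4-bis(triethylsilyloxy)-1,2,3,4-tetrahydronaphthalen-1-yl]-4-hydroxy-2H-pyran-2-one, via silyl enol ether 23 (not isolated)
Conditions: LiN(SiMe3)2, Me3SiCl, THF, −78 °C; solvent exchange; then 22, 2,6-di-tert-butylpyridine, Et2O, −78 °C to 25 °C
Reagents that add atoms: none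
Why: Kinetic enolisation at the methyl group (the ring C–H is hindered and keeps its configuration), then Effenberger pyrone synthesis: C-acylation of the enol silane and ring closure by O-acylation.

**Step 13**
Reactants: 24 6-[(1S,2R,4S)-5-(benzyloxy)-2-phenyl-2,4-bis(triethylsilyloxy)-1,2,3,4-tetrahydronaphthalen-1-yl]-4-hydroxy-2H-pyran-2-one
Product: 25 6-[(1R,2R,4S)-5-(benzyloxy)-2,4-dihydroxy-2-phenyl-1,2,3,4-tetrahydronaphthalen-1-yl]-4-hydroxy-2H-pyran-2-one
Conditions: HF·pyridine, pyridine/THF, 0 °C to 25 °C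
Reagents that add atoms: none
Why: Buffered fluoride desilylation frees both alcohols without the acid or base that would dehydrate the benzylic positions (the descriptor at the ring carbon changes by priority only).

**Step 14**
Reactants: 25 6-[(1R,2R,4S)-5-(benzyloxy)-2,4-dihydroxy-2-phenyl-1,2,3,4-tetrahydronaphthalen-1-yl]-4-hydroxy-2H-pyran-2-one
Product: 26 6-[(1R,2R)-5-(benzyloxy)-2-hydroxy-4-oxo-2-phenyl-1,2,3,4-tetrahydronaphthalen-1-yl]-4-hydroxy-2H-pyran-2-one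
Conditions: MnO2 (activated, excess), CH2Cl2, 25 °C
Reagents that add atoms: none
Why: Chemoselective oxidation of the secondary benzylic alcohol (tertiary alcohol and enolic pyrone are inert) gives the β-hydroxy tetralone under neutral conditions and removes the controlling stereocentre.

**Step 15**
Reactants: 5 2-(benzyloxy)-6-bromobenzaldehyde; 27 phenylacetylene
Product: 29 1-[2-(benzyloxy)-6-bromophenyl]-3-phenylprop-2-yn-1-ol (racemic), via lithium phenylacetylide 28 (not isolated)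
Conditions: 27, n-BuLi, THF, −78 °C; then 5, −78 °C to 0 °C; aq. work-up
Reagents that add atoms: none
Why: 1,2-Addition of the preformed acetylide to the aldehyde; the carbinol centre is removed in the next step.

**Step 16**
Reactants: 29 1-[2-(benzyloxy)-6-bromophenyl]-3-phenylprop-2-yn-1-ol
Product: 30 1-[2-(benzyloxy)-6-bromophenyl]-3-phenylprop-2-yn-1-one
Conditions: MnO2, CH2Cl2, 25 °C
Reagents that add atoms: none
Why: Oxidation of the propargylic/benzylic alcohol to the ynone Michael acceptor.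

**Step 17**
Reactants: 30 1-[2-(benzyloxy)-6-bromophenyl]-3-phenylprop-2-yn-1-one; 31 pentane-2,4-dione
Product: 34 1-[5-(benzyloxy)-4-hydroxy-2-phenylnaphthalen-1-yl]ethan-1-one, via Michael adduct 32 (not isolated), via diacetyl naphthalenone 33 (not isolated)
Conditions: 31 (1.5 equiv), Cs2CO3, CuI (10 mol %), L-proline (20 mol %), wet DMSO, 25 °C then 90 °C; acidic work-up
Reagents that add atoms: none
Why: Domino Michael addition to the ynone, CuI-catalysed intramolecular C-arylation (Hurtley type) at C–Br and retro-Claisen loss of one acetyl, which aromatises the new ring; the doubly ortho-substituted aryl ketone is too hindered for the competing aldol benzannulation.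

**Step 18**
Reactants: 34 1-[5-(benzyloxy)-4-hydroxy-2-phenylnaphthalen-1-yl]ethan-1-one
Product: 35 1-[4,5-bis(benzyloxy)-2-phenylnaphthalen-1-yl]ethan-1-one
Conditions: BnBr, K2CO3, DMF, 60 °C
Reagents that add atoms: benzyl bromide, BrCc1ccccc1
Why: Williamson etherification of the naphthol, so that only the pyrone can react with the iminium salt in step 20.

**Step 19**
Reactants: 35 1-[4,5-bis(benzyloxy)-2-phenylnaphthalen-1-yl]ethan-1-one; 22 malonyl dichloride
Product: 37 6-[4,5-bis(benzyloxy)-2-phenylnaphthalen-1-yl]-4-hydroxy-2H-pyran-2-one, via silyl enol ether 36 (not isolated)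
Conditions: LiN(SiMe3)2, Me3SiCl, THF, −78 °C; solvent exchange; then 22, 2,6-di-tert-butylpyridine, Et2O, −78 °C to 25 °C
Reagents that add atoms: none
Why: Effenberger pyrone synthesis on an aryl methyl ketone; acylation occurs at the unhindered terminal carbon, so the crowded aryl–pyrone bond need not be formed by coupling.

**Step 20**
Reactants: 37 6-[4,5-bis(benzyloxy)-2-phenylnaphthalen-1-yl]-4-hydroxy-2H-pyran-2-one; 38 N,N-dimethylmethyleneiminium iodide
Product: 39 6-[4,5-bis(benzyloxy)-2-phenylnaphthalen-1-yl]-3-[(dimethylamino)methyl]-4-hydroxy-2H-pyran-2-one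
Conditions: 38 (1.05 equiv), CH2Cl2, 0 °C to 25 °C; then aq. NaHCO3
Reagents that add atoms: none
Why: Mannich aminomethylation at C3 of the enolic pyrone, the only nucleophilic carbon once the naphthol oxygens are benzylated.

**Step 21**
Reactants: 26 6-[(1R,2R)-5-(benzyloxy)-2-hydroxy-4-oxo-2-phenyl-1,2,3,4-tetrahydronaphthalen-1-yl]-4-hydroxy-2H-pyran-2-one; 39 6-[4,5-bis(benzyloxy)-2-phenylnaphthalen-1-yl]-3-[(dimethylamino)methyl]-4-hydroxy-2H-pyran-2-one
Product: 41 3-({6-[4,5-bis(benzyloxy)-2-phenylnaphthalen-1-yl]-4-hydroxy-2-oxo-2H-pyran-3-yl}methyl)-6-[(1R,2R)-5-(benzyloxy)-2-hydroxy-4-oxo-2-phenyl-1,2,3,4-tetrahydronaphthalen-1-yl]-4-hydroxy-2H-pyran-2-one, via methylidene dione 40 (not isolated)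
Conditions: 26 (1.0 equiv), 39 (1.2 equiv), MeCN, 60 °C; dilute KHSO4 wash
Reagents that add atoms: none
Why: Loss of Me2NH from the zwitterionic Mannich base gives a quinone-methide-like 3-methylidene dione that is trapped by C3 of the pyrone of 26 (stepwise Knoevenagel–Michael bridging), so 26 cannot homodimerise and its stereocentres are not touched.

**Step 22**
Reactants: 41 tri-O-benzyl wailupemycin I (name as in step 21)
Product: 42 wailupemycin I, 3-{[6-(4,5-dihydroxy-2-phenylnaphthalen-1-yl)-4-hydroxy-2-oxo-2H-pyran-3-yl]methyl}-6-[(1R,2R)-2,5-dihydroxy-4-oxo-2-phenyl-1,2,3,4-tetrahydronaphthalen-1-yl]-4-hydroxy-2H-pyran-2-one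
Conditions: H2 (1 atm), Pd/C (10 wt %), EtOAc/EtOH 1:1, 25 °C
Reagents that add atoms: none
Why: Hydrogenolysis of the three aryl benzyl ethers under neutral conditions; tertiary alcohol, aryl ketone and pyrones are expected to survive at 1 atm with monitoring.

**Compound list**
1 | 3-bromophenol | Oc1cccc(Br)c1 | starting material
2 | 1-(benzyloxy)-3-bromobenzene | Brc1cccc(OCc2ccccc2)c1 | intermediate
3 | N,N-dimethylformamide | CN(C)C=O | starting material
4 | [2-(benzyloxy)-6-bromophenyl]lithium | [Li]c1c(Br)cccc1OCc1ccccc1 | intermediate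
5 | 2-(benzyloxy)-6-bromobenzaldehyde | O=Cc1c(Br)cccc1OCc1ccccc1 | intermediate
6 | potassium ethenyltrifluoroborate | [K+].C=C[B-](F)(F)F | starting material
7 | 2-(benzyloxy)-6-ethenylbenzaldehyde | O=Cc1c(C=C)cccc1OCc1ccccc1 | intermediate
8 | prop-2-yn-1-ol | C#CCO | starting material
9 | phenylmagnesium bromide | Br[Mg]c1ccccc1 | starting material
10 | bromomagnesium (2Z)-3-(bromomagnesio)-2-phenylprop-2-en-1-olate | Br[Mg]/C=C(/c1ccccc1)CO[Mg]Br | intermediate
11 | 2-phenylprop-2-en-1-ol | C=C(CO)c1ccccc1 | intermediate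
12 | 4,4,5,5-tetramethyl-2-(2-phenylprop-2-en-1-yl)-1,3,2-dioxaborolane | C=C(CB1OC(C)(C)C(C)(C)O1)c1ccccc1 | intermediate
13 | 2-{[(1S)-1-[2-(benzyloxy)-6-ethenylphenyl]-3-phenylbut-3-en-1-yl]oxy}-4,4,5,5-tetramethyl-1,3,2-dioxaborolane | C=C(c1ccccc1)C[C@H](OB1OC(C)(C)C(C)(C)O1)c1c(C=C)cccc1OCc1ccccc1 | intermediate
14 | (1S)-1-[2-(benzyloxy)-6-ethenylphenyl]-3-phenylbut-3-en-1-ol | C=C(c1ccccc1)C[C@H](O)c1c(C=C)cccc1OCc1ccccc1 | intermediate
15 | (1S)-8-(benzyloxy)-3-phenyl-1,2-dihydronaphthalen-1-ol | O[C@H]1CC(c2ccccc2)=Cc2cccc(OCc3ccccc3)c21 | intermediate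
16 | (1aS,3S,7bS)-4-(benzyloxy)-1a-phenyl-1a,2,3,7b-tetrahydronaphtho[1,2-b]oxiren-3-ol (epoxide cis to OH) | O[C@H]1C[C@@]2(c3ccccc3)O[C@H]2c2cccc(OCc3ccccc3)c21 | intermediate
17 | bromo(prop-1-en-2-yl)magnesium | CC(=C)[Mg]Br | starting material
18 | (1S,3R,4R)-8-(benzyloxy)-3-phenyl-4-(prop-1-en-2-yl)-1,2,3,4-tetrahydronaphthalene-1,3-diol | O[C@H]1C[C@](O)(c2ccccc2)[C@H](C(C)=C)c2cccc(OCc3ccccc3)c21 | intermediate
19 | (1S,3R,4R)-8-(benzyloxy)-3-phenyl-4-(prop-1-en-2-yl)-1,3-bis(triethylsilyloxy)-1,2,3,4-tetrahydronaphthalene | CC[Si](CC)(CC)O[C@H]1C[C@](O[Si](CC)(CC)CC)(c2ccccc2)[C@H](C(C)=C)c2cccc(OCc3ccccc3)c21 | intermediate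
20 | 3-[(1R,2R,4S)-5-(benzyloxy)-2-phenyl-2,4-bis(triethylsilyloxy)-1,2,3,4-tetrahydronaphthalen-1-yl]-3-methyl-1,2,4-trioxolane (both epimers at the trioxolane carbon) | CC[Si](CC)(CC)O[C@H]1C[C@](O[Si](CC)(CC)CC)(c2ccccc2)[C@H](C2(C)OCOO2)c2cccc(OCc3ccccc3)c21 | intermediate
21 | 1-[(1R,2R,4S)-5-(benzyloxy)-2-phenyl-2,4-bis(triethylsilyloxy)-1,2,3,4-tetrahydronaphthalen-1-yl]ethan-1-one | CC[Si](CC)(CC)O[C@H]1C[C@](O[Si](CC)(CC)CC)(c2ccccc2)[C@H](C(C)=O)c2cccc(OCc3ccccc3)c21 | intermediate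
22 | malonyl dichloride (propanedioyl dichloride) | O=C(Cl)CC(=O)Cl | starting material
23 | {1-[(1S,2R,4S)-5-(benzyloxy)-2-phenyl-2,4-bis(triethylsilyloxy)-1,2,3,4-tetrahydronaphthalen-1-yl]ethenyl}oxy(trimethyl)silane | CC[Si](CC)(CC)O[C@H]1C[C@](O[Si](CC)(CC)CC)(c2ccccc2)[C@H](C(=C)O[Si](C)(C)C)c2cccc(OCc3ccccc3)c21 | intermediate
24 | 6-[(1S,2R,4S)-5-(benzyloxy)-2-phenyl-2,4-bis(triethylsilyloxy)-1,2,3,4-tetrahydronaphthalen-1-yl]-4-hydroxy-2H-pyran-2-one | CC[Si](CC)(CC)O[C@H]1C[C@](O[Si](CC)(CC)CC)(c2ccccc2)[C@H](c2cc(O)cc(=O)o2)c2cccc(OCc3ccccc3)c21 | intermediate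
25 | 6-[(1R,2R,4S)-5-(benzyloxy)-2,4-dihydroxy-2-phenyl-1,2,3,4-tetrahydronaphthalen-1-yl]-4-hydroxy-2H-pyran-2-one | O[C@H]1C[C@](O)(c2ccccc2)[C@H](c2cc(O)cc(=O)o2)c2cccc(OCc3ccccc3)c21 | intermediate
26 | 6-[(1R,2R)-5-(benzyloxy)-2-hydroxy-4-oxo-2-phenyl-1,2,3,4-tetrahydronaphthalen-1-yl]-4-hydroxy-2H-pyran-2-one | O=C1C[C@](O)(c2ccccc2)[C@H](c2cc(O)cc(=O)o2)c2cccc(OCc3ccccc3)c21 | intermediate
27 | phenylacetylene | C#Cc1ccccc1 | starting material
28 | lithium phenylacetylide | [Li]C#Cc1ccccc1 | intermediate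
29 | 1-[2-(benzyloxy)-6-bromophenyl]-3-phenylprop-2-yn-1-ol (racemic) | OC(C#Cc1ccccc1)c1c(Br)cccc1OCc1ccccc1 | intermediate
30 | 1-[2-(benzyloxy)-6-bromophenyl]-3-phenylprop-2-yn-1-one | O=C(C#Cc1ccccc1)c1c(Br)cccc1OCc1ccccc1 | intermediate
31 | pentane-2,4-dione | CC(=O)CC(C)=O | starting material
32 | 3-{3-[2-(benzyloxy)-6-bromophenyl]-3-oxo-1-phenylprop-1-en-1-yl}pentane-2,4-dione (alkene isomers interconvert) | CC(=O)C(C(C)=O)C(=CC(=O)c1c(Br)cccc1OCc1ccccc1)c1ccccc1 | intermediate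
33 | 4,4-diacetyl-8-(benzyloxy)-3-phenylnaphthalen-1(4H)-one | CC(=O)C1(C(C)=O)C(c2ccccc2)=CC(=O)c2c(OCc3ccccc3)cccc21 | intermediate
34 | 1-[5-(benzyloxy)-4-hydroxy-2-phenylnaphthalen-1-yl]ethan-1-one | CC(=O)c1c(-c2ccccc2)cc(O)c2c(OCc3ccccc3)cccc12 | intermediate
35 | 1-[4,5-bis(benzyloxy)-2-phenylnaphthalen-1-yl]ethan-1-one | CC(=O)c1c(-c2ccccc2)cc(OCc2ccccc2)c2c(OCc3ccccc3)cccc12 | intermediate
36 | {1-[4,5-bis(benzyloxy)-2-phenylnaphthalen-1-yl]ethenyl}oxy(trimethyl)silane | C=C(O[Si](C)(C)C)c1c(-c2ccccc2)cc(OCc2ccccc2)c2c(OCc3ccccc3)cccc12 | intermediate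
37 | 6-[4,5-bis(benzyloxy)-2-phenylnaphthalen-1-yl]-4-hydroxy-2H-pyran-2-one | O=c1cc(O)cc(-c2c(-c3ccccc3)cc(OCc3ccccc3)c3c(OCc4ccccc4)cccc23)o1 | intermediate
38 | N,N-dimethylmethyleneiminium iodide (Eschenmoser's salt) | C[N+](C)=C.[I-] | starting material
39 | 6-[4,5-bis(benzyloxy)-2-phenylnaphthalen-1-yl]-3-[(dimethylamino)methyl]-4-hydroxy-2H-pyran-2-one | CN(C)Cc1c(O)cc(-c2c(-c3ccccc3)cc(OCc3ccccc3)c3c(OCc4ccccc4)cccc23)oc1=O | intermediate
40 | 6-[4,5-bis(benzyloxy)-2-phenylnaphthalen-1-yl]-3-methylidene-2H-pyran-2,4(3H)-dione | C=C1C(=O)C=C(-c2c(-c3ccccc3)cc(OCc3ccccc3)c3c(OCc4ccccc4)cccc23)OC1=O | intermediate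
41 | 3-({6-[4,5-bis(benzyloxy)-2-phenylnaphthalen-1-yl]-4-hydroxy-2-oxo-2H-pyran-3-yl}methyl)-6-[(1R,2R)-5-(benzyloxy)-2-hydroxy-4-oxo-2-phenyl-1,2,3,4-tetrahydronaphthalen-1-yl]-4-hydroxy-2H-pyran-2-one | O=C1C[C@](O)(c2ccccc2)[C@H](c2cc(O)c(Cc3c(O)cc(-c4c(-c5ccccc5)cc(OCc5ccccc5)c5c(OCc6ccccc6)cccc45)oc3=O)c(=O)o2)c2cccc(OCc3ccccc3)c21 | intermediate
42 | wailupemycin I, 3-{[6-(4,5-dihydroxy-2-phenylnaphthalen-1-yl)-4-hydroxy-2-oxo-2H-pyran-3-yl]methyl}-6-[(1R,2R)-2,5-dihydroxy-4-oxo-2-phenyl-1,2,3,4-tetrahydronaphthalen-1-yl]-4-hydroxy-2H-pyran-2-one | O=C1C[C@](O)(c2ccccc2)[C@H](c2cc(O)c(Cc3c(O)cc(-c4c(-c5ccccc5)cc(O)c5c(O)cccc45)oc3=O)c(=O)o2)c2cccc(O)c21 | target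

**Totals**
Total step count: 22. Longest linear sequence: 14 steps (steps 1, 2, 3, 6 to 14, 21, 22). The naphthalene branch (steps 15 to 20) and the allylboronate branch (steps 4, 5) run in parallel.

**Three steps most likely to fail, with fallbacks**

Step 12 (one-flask enol silane/malonyl dichloride annulation on a hindered, acid-sensitive ketone). The fallback sets out from epoxide 16 and comes back at 24. Open 16 with vinylmagnesium bromide/CuI (same anti SN2 course) to give (1S,3R,4R)-8-(benzyloxy)-4-ethenyl-3-phenyl-1,2,3,4-tetrahydronaphthalene-1,3-diol F1. Silylate with Et3SiOTf/2,6-lutidine to (1S,3R,4R)-8-(benzyloxy)-4-ethenyl-3-phenyl-1,3-bis(triethylsilyloxy)-1,2,3,4-tetrahydronaphthalene F2. Ozonise (O3; Me2S) to (1R,2R,4S)-5-(benzyloxy)-2-phenyl-2,4-bis(triethylsilyloxy)-1,2,3,4-tetrahydronaphthalene-1-carbaldehyde F3. Add the dianion of methyl acetoacetate (NaH then n-BuLi, THF, −78 °C) to give methyl 5-[(1S,2R,4S)-5-(benzyloxy)-2-phenyl-2,4-bis(triethylsilyloxy)-1,2,3,4-tetrahydronaphthalen-1-yl]-5-hydroxy-3-oxopentanoate F4 (both carbinol epimers). Oxidise with Dess–Martin periodinane to methyl 5-[(1R,2R,4S)-5-(benzyloxy)-2-phenyl-2,4-bis(triethylsilyloxy)-1,2,3,4-tetrahydronaphthalen-1-yl]-3,5-dioxopentanoate F5. Close the pyrone with DBU in toluene (loss of methanol) to reach 24.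

Step 17 (domino annulation; the aldol benzannulation to a terphenyl phenol or a stalled C-arylation are the failure modes). The fallback sets out from diol 18 of the other branch and comes back at 35. Oxidise the benzylic carbinol of 18 with MnO2 to (3R,4R)-8-(benzyloxy)-3-hydroxy-3-phenyl-4-(prop-1-en-2-yl)-3,4-dihydronaphthalen-1(2H)-one F6. Dehydrate and aromatise with K2CO3 in MeOH (E1cB, then enolisation) to 8-(benzyloxy)-3-phenyl-4-(prop-1-en-2-yl)naphthalen-1-ol F7. Benzylate (BnBr, K2CO3, DMF) to 1,8-bis(benzyloxy)-3-phenyl-4-(prop-1-en-2-yl)naphthalene F8. Cleave the isopropenyl group with OsO4 (cat.)/NaIO4 to reach 35.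

Step 21 (thermal Mannich-base coupling; scrambling to homodimers or amine-induced dehydration of the β-hydroxy ketone are the risks). The fallback sets out from 37 and comes back at 41. Condense 37 with aqueous formaldehyde and sodium benzenesulfinate (HCO2H, EtOH/H2O, 25 °C) to the bench-stable sulfone 6-[4,5-bis(benzyloxy)-2-phenylnaphthalen-1-yl]-4-hydroxy-3-[(phenylsulfonyl)methyl]-2H-pyran-2-one F9. Stir F9 with 26 and NaHCO3 in THF/H2O at 25 °C: sulfinate is expelled at room temperature and the same methylidene dione 40 is trapped by 26 to give 41.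

**Further compounds**
F1 | step 12 | (1S,3R,4R)-8-(benzyloxy)-4-ethenyl-3-phenyl-1,2,3,4-tetrahydronaphthalene-1,3-diol | O[C@H]1C[C@](O)(c2ccccc2)[C@H](C=C)c2cccc(OCc3ccccc3)c21
F2 | step 12 | (1S,3R,4R)-8-(benzyloxy)-4-ethenyl-3-phenyl-1,3-bis(triethylsilyloxy)-1,2,3,4-tetrahydronaphthalene | CC[Si](CC)(CC)O[C@H]1C[C@](O[Si](CC)(CC)CC)(c2ccccc2)[C@H](C=C)c2cccc(OCc3ccccc3)c21
F3 | step 12 | (1R,2R,4S)-5-(benzyloxy)-2-phenyl-2,4-bis(triethylsilyloxy)-1,2,3,4-tetrahydronaphthalene-1-carbaldehyde | CC[Si](CC)(CC)O[C@H]1C[C@](O[Si](CC)(CC)CC)(c2ccccc2)[C@H](C=O)c2cccc(OCc3ccccc3)c21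
F4 | step 12 | methyl 5-[(1S,2R,4S)-5-(benzyloxy)-2-phenyl-2,4-bis(triethylsilyloxy)-1,2,3,4-tetrahydronaphthalen-1-yl]-5-hydroxy-3-oxopentanoate (both carbinol epimers) | CC[Si](CC)(CC)O[C@H]1C[C@](O[Si](CC)(CC)CC)(c2ccccc2)[C@H](C(O)CC(=O)CC(=O)OC)c2cccc(OCc3ccccc3)c21
F5 | step 12 | methyl 5-[(1R,2R,4S)-5-(benzyloxy)-2-phenyl-2,4-bis(triethylsilyloxy)-1,2,3,4-tetrahydronaphthalen-1-yl]-3,5-dioxopentanoate | CC[Si](CC)(CC)O[C@H]1C[C@](O[Si](CC)(CC)CC)(c2ccccc2)[C@H](C(=O)CC(=O)CC(=O)OC)c2cccc(OCc3ccccc3)c21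
F6 | step 17 | (3R,4R)-8-(benzyloxy)-3-hydroxy-3-phenyl-4-(prop-1-en-2-yl)-3,4-dihydronaphthalen-1(2H)-one | O=C1C[C@](O)(c2ccccc2)[C@H](C(C)=C)c2cccc(OCc3ccccc3)c21
F7 | step 17 | 8-(benzyloxy)-3-phenyl-4-(prop-1-en-2-yl)naphthalen-1-ol | CC(=C)c1c(-c2ccccc2)cc(O)c2c(OCc3ccccc3)cccc12
F8 | step 17 | 1,8-bis(benzyloxy)-3-phenyl-4-(prop-1-en-2-yl)naphthalene | CC(=C)c1c(-c2ccccc2)cc(OCc2ccccc2)c2c(OCc3ccccc3)cccc12
F9 | step 21 | 6-[4,5-bis(benzyloxy)-2-phenylnaphthalen-1-yl]-4-hydroxy-3-[(phenylsulfonyl)methyl]-2H-pyran-2-one | O=S(=O)(Cc1c(O)cc(-c2c(-c3ccccc3)cc(OCc3ccccc3)c3c(OCc4ccccc4)cccc23)oc1=O)c1ccccc1
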